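All runs come from a simulation for substances that don't exist; scatter was added.

With 0.40 M of substrate and 2.5 mol% of free catalyst charged, you want a quick factor on the rate at 10% conversion.

the same everywhere: substrate 0.40 M

| run | free catalyst | remark |
|---|---|---|
| noon | 3.8 mol% | run made earlier |
| flask | 2.5 mol% |  |

- noon (time / min: target / %): 20.0: 15.0; 40.0: 26.9; 60.0: 36.7; 80.0: 44.2; 90.0: 47.9; 120: 56.3

(readings scatter by 0.3 percentage points)

- the analysis behind the earlier runs scatters by 0.3 percentage points, standard deviation
- reactions considered so far: free catalyst -> spent catalyst; substrate + free catalyst -> free catalyst + target; 2 free catalyst <-> resting dimer
- no earlier run changes the charge of free catalyst; that part of a forecast is a guess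

1. factor on the rate of making target when 10% of the substrate are converted if free catalyst is charged twice over
2. factor on the rate when 10% of the substrate are converted if free catalyst is charged at 25 mol% instead

A rate that follows the charge is one end of the answer. In the noon run, reading target as conversion, the first-order constant falls from 0.00813 min⁻¹ at the start to 0.00586 min⁻¹ over the last interval. So working catalyst is being lost. But that run has one loading and is silent on the order in catalyst.

Target is made at k[substrate][free catalyst], and at equal conversion [substrate] is equal. The factor on the rate is therefore the factor on the charge, here 10.0, times the kept share: the free share of the catalyst in the richer flask over that in the poorer. With no dimer it is about 1. With the catalyst resting as dimer, its resting state, [free catalyst] goes as the root of the charge, and the kept share is 0.316. Joining the ends at the middle of the order, I commit to 1.68 on doubling and 5.62 at 25 mol%.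

The forecast stands above my join, at 1.8 and 6.5: “Since dimerisation is proposed and bites harder at high loading, I take an intermediate position”.

The simulation gives 1.57 and 3.92.

    free catalyst → spent catalyst (k = 2.75 × 10⁻⁴ s⁻¹)
    substrate + free catalyst → free catalyst + target (k = 0.0293 M⁻¹ s⁻¹)
    2 free catalyst ⇌ resting dimer, settled at all times (K = 231 M⁻¹)

At 10% conversion the flask holds 34.6% of its catalyst free and 55.5% as resting dimer, while the 25 mol% charge holds 13.6% and 85.4%, and the rate factor of 3.92 stays below the charge factor of 10.0. The kept share is 0.392 from the rates and 0.393 from the free shares, above the dimer end of 0.316, and for the doubled flask it is 0.785.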